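**Strategy**

The C3–O aryl ether is disconnected into two coumarins that share one benzenoid ring: C4a (carbon), C5–H, C6–OMe, C7–O, C8–OMe, C8a–O. The key step exploits exactly this array. In one operation it joins acyclic 1,3-dimethoxyacetone (C6–C7–C8, its ketone oxygen becoming the unique C7 oxygen) to diethyl ethoxymethylenemalonate (C5, C4a, C8a, future C4) by addition–elimination, C-acylation and aromatisation; the precursor is simply this symmetrical ketone and the malonate, both purchased. The derived salicylaldehyde serves twice: Wittig lactonisation gives isofraxidin, and Perkin condensation of its 7-oxyacetic acid with a second aldehyde portion builds the 3-aryloxycoumarin.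

Key step: step 1

Remark: the target has no stereocentre, so no stereocontrol is needed; coumarin numbering is used for both halves, and tert-butyl bromoacetate replaces the ethyl ester so that the acid can be freed without base.

**Route**

Step 1
Reactants: 1 1,3-dimethoxyacetone; 2 diethyl ethoxymethylenemalonate
Product: 4 ethyl 2,4-dihydroxy-3,5-dimethoxybenzoate, via alkylidene malonate 3 (not isolated)
Conditions: NaOEt (3 equiv), EtOH, 0 °C, slow addition of 2, then reflux, Ar; aq. HCl
Reagents that add atoms: none
Why: Proposed new method: ethoxide generates the enolate of 1, which adds to the β-carbon of 2 and expels ethoxide (C5–C6 bond) to give 3, held as its stabilised dienolate; the second methoxymethylene carbon then attacks the ester that necessarily lies cis to the ketone chain (C8–C8a bond), and loss of ethoxide followed by enolisation should give the resorcylate as its phenoxide. The closest known reaction types are the (3+3) cyclocondensation of acetonedicarboxylates with alkoxymethylenemalonates, the formation of 2-pyrone-3-carboxylates from simple ketone enolates and alkoxymethylenemalonates, and the alkoxide-induced isomerisation of 2-pyrones to resorcylates. The one ring formed, the benzenoid ring of each coumarin half, closes by a 6-exo-trig Dieckmann-type C-acylation. No stereocentre is created, and the CH(OMe) centre of 3 disappears on aromatisation. The step needs C- over O-acylation: O-closure gives a 2-pyrone that ethoxide in ethanol can reopen, whereas C-closure ends in an aromatic phenoxide that does not revert, so excess ethoxide at reflux should drain the equilibrium towards 4; the symmetry of 1 removes any regiochemical choice and the matched ethoxide/ethyl ester pair prevents ester scrambling.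

Step 2
Reactants: 4 ethyl 2,4-dihydroxy-3,5-dimethoxybenzoate
Product: 5 ethyl 4-(benzyloxy)-2-hydroxy-3,5-dimethoxybenzoate
Conditions: BnBr (1.05 equiv), K2CO3 (1.1 equiv), acetone, 50 °C
Reagents that add atoms: benzyl bromide, BrCc1ccccc1
Why: Williamson etherification in which the 2-OH, hydrogen-bonded to the ester carbonyl and the weaker acid, stays protonated while one equivalent of mild base ionises and alkylates only the 4-OH para to the ester.

Step 3
Reactants: 5 ethyl 4-(benzyloxy)-2-hydroxy-3,5-dimethoxybenzoate
Product: 6 3-(benzyloxy)-6-(hydroxymethyl)-2,4-dimethoxyphenol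
Conditions: LiAlH4, THF, 0 °C to rt; aq. KNaC4H4O6 (potassium sodium tartrate)
Reagents that add atoms: none
Why: Hydride reduction of the ester to the primary alcohol with LiAlH4, the phenol being carried as its aluminate and the benzyl and methyl ethers being inert.

Step 4
Reactants: 6 3-(benzyloxy)-6-(hydroxymethyl)-2,4-dimethoxyphenol
Product: 7 4-(benzyloxy)-2-hydroxy-3,5-dimethoxybenzaldehyde
Conditions: activated MnO2 (10 equiv), CH2Cl2, rt
Reagents that add atoms: none
Why: Chemoselective MnO2 oxidation of a benzylic alcohol, which stops at the hydrogen-bonded salicylaldehyde and leaves the phenol and ethers alone.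

Step 5
Reactants: 7 4-(benzyloxy)-2-hydroxy-3,5-dimethoxybenzaldehyde; 8 ethyl (triphenylphosphoranylidene)acetate
Product: 11 7-(benzyloxy)-6,8-dimethoxy-2H-chromen-2-one, via (E)-cinnamate 9 (not isolated), via (Z)-cinnamate 10 (not isolated)
Conditions: PhNEt2, reflux (about 215 °C), Ar
Reagents that add atoms: none
Why: Wittig olefination with a stabilised ylide followed by thermal E-to-Z equilibration and lactonisation of the ortho-hydroxycinnamate, the standard one-pot coumarin synthesis from salicylaldehydes, the ring fixing the alkene geometry.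

Step 6
Reactants: 11 7-(benzyloxy)-6,8-dimethoxy-2H-chromen-2-one
Product: 12 7-hydroxy-6,8-dimethoxy-2H-chromen-2-one (isofraxidin)
Conditions: H2 (1 atm), 10% Pd/C, EtOAc–MeOH, rt
Reagents that add atoms: none
Why: Catalytic hydrogenolysis of the aryl benzyl ether, which at 1 atm and room temperature should be faster than reduction of the conjugated lactone double bond.

Step 7
Reactants: 12 isofraxidin; 13 tert-butyl bromoacetate
Product: 14 tert-butyl 2-[(6,8-dimethoxy-2-oxo-2H-chromen-7-yl)oxy]acetate
Conditions: K2CO3, DMF, 50 °C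
Reagents that add atoms: none
Why: Williamson etherification of the acidic coumarin phenol with a reactive α-bromo ester, under carbonate conditions that do not open the lactone.

Step 8
Reactants: 14 tert-butyl 2-[(6,8-dimethoxy-2-oxo-2H-chromen-7-yl)oxy]acetate
Product: 15 2-[(6,8-dimethoxy-2-oxo-2H-chromen-7-yl)oxy]acetic acid
Conditions: TFA, CH2Cl2, rt
Reagents that add atoms: none
Why: Acidolysis of the tert-butyl ester with loss of 2-methylpropene frees the acid without exposing the lactone to hydroxide.

Step 9
Reactants: 15 2-[(6,8-dimethoxy-2-oxo-2H-chromen-7-yl)oxy]acetic acid; 7 4-(benzyloxy)-2-hydroxy-3,5-dimethoxybenzaldehyde (second portion)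
Product: 18 7-(benzyloxy)-3-[(6,8-dimethoxy-2-oxo-2H-chromen-7-yl)oxy]-6,8-dimethoxy-2H-chromen-2-one, via mixed anhydride 16 (not isolated), via aryl ester 17 (not isolated)
Conditions: Ac2O, Et3N, 110 °C
Reagents that add atoms: none
Why: Perkin–Oglialoro condensation, in which the mixed anhydride acylates the phenol of 7 and the α-aryloxy ester enolate closes onto the aldehyde by intramolecular aldol condensation, the classical route from aryloxyacetic acids and salicylaldehydes to 3-aryloxycoumarins.

Step 10
Reactants: 18 7-(benzyloxy)-3-[(6,8-dimethoxy-2-oxo-2H-chromen-7-yl)oxy]-6,8-dimethoxy-2H-chromen-2-one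
Product: 19 7-hydroxy-3-[(6,8-dimethoxy-2-oxo-2H-chromen-7-yl)oxy]-6,8-dimethoxy-2H-chromen-2-one (target)
Conditions: H2 (1 atm), 10% Pd/C, THF–MeOH, rt
Reagents that add atoms: none
Why: Hydrogenolysis of the remaining benzyl ether as in step 6 should release the C7 phenol while the methyl ethers, the diaryl ether and both lactones stay intact.

**Compound list**

1 | 1,3-dimethoxyacetone | COCC(=O)COC | starting material
2 | diethyl ethoxymethylenemalonate | CCOC=C(C(=O)OCC)C(=O)OCC | starting material
3 | diethyl 2-(2,4-dimethoxy-3-oxobutylidene)propanedioate (racemic at the CH(OMe) carbon, present as its sodium dienolate) | CCOC(=O)C(=CC(OC)C(=O)COC)C(=O)OCC | intermediate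
4 | ethyl 2,4-dihydroxy-3,5-dimethoxybenzoate | CCOC(=O)c1cc(OC)c(O)c(OC)c1O | intermediate
5 | ethyl 4-(benzyloxy)-2-hydroxy-3,5-dimethoxybenzoate | CCOC(=O)c1cc(OC)c(OCc2ccccc2)c(OC)c1O | intermediate
6 | 3-(benzyloxy)-6-(hydroxymethyl)-2,4-dimethoxyphenol | OCc1cc(OC)c(OCc2ccccc2)c(OC)c1O | intermediate
7 | 4-(benzyloxy)-2-hydroxy-3,5-dimethoxybenzaldehyde | O=Cc1cc(OC)c(OCc2ccccc2)c(OC)c1O | intermediate
8 | ethyl (triphenylphosphoranylidene)acetate | CCOC(=O)C=P(c1ccccc1)(c1ccccc1)c1ccccc1 | starting material
9 | ethyl (E)-3-[4-(benzyloxy)-2-hydroxy-3,5-dimethoxyphenyl]prop-2-enoate | CCOC(=O)/C=C/c1cc(OC)c(OCc2ccccc2)c(OC)c1O | intermediate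
10 | ethyl (Z)-3-[4-(benzyloxy)-2-hydroxy-3,5-dimethoxyphenyl]prop-2-enoate | CCOC(=O)/C=C\c1cc(OC)c(OCc2ccccc2)c(OC)c1O | intermediate
11 | 7-(benzyloxy)-6,8-dimethoxy-2H-chromen-2-one | COc1cc2ccc(=O)oc2c(OC)c1OCc1ccccc1 | intermediate
12 | 7-hydroxy-6,8-dimethoxy-2H-chromen-2-one (isofraxidin) | COc1cc2ccc(=O)oc2c(OC)c1O | intermediate
13 | tert-butyl bromoacetate | CC(C)(C)OC(=O)CBr | starting material
14 | tert-butyl 2-[(6,8-dimethoxy-2-oxo-2H-chromen-7-yl)oxy]acetate | COc1cc2ccc(=O)oc2c(OC)c1OCC(=O)OC(C)(C)C | intermediate
15 | 2-[(6,8-dimethoxy-2-oxo-2H-chromen-7-yl)oxy]acetic acid | COc1cc2ccc(=O)oc2c(OC)c1OCC(=O)O | intermediate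
16 | acetic 2-[(6,8-dimethoxy-2-oxo-2H-chromen-7-yl)oxy]acetic anhydride | CC(=O)OC(=O)COc1c(OC)cc2ccc(=O)oc2c1OC | intermediate
17 | 3-(benzyloxy)-6-formyl-2,4-dimethoxyphenyl 2-[(6,8-dimethoxy-2-oxo-2H-chromen-7-yl)oxy]acetate | O=Cc1cc(OC)c(OCc2ccccc2)c(OC)c1OC(=O)COc1c(OC)cc2ccc(=O)oc2c1OC | intermediate
18 | 7-(benzyloxy)-3-[(6,8-dimethoxy-2-oxo-2H-chromen-7-yl)oxy]-6,8-dimethoxy-2H-chromen-2-one | COc1cc2cc(Oc3c(OC)cc4ccc(=O)oc4c3OC)c(=O)oc2c(OC)c1OCc1ccccc1 | intermediate
19 | 7-hydroxy-3-[(6,8-dimethoxy-2-oxo-2H-chromen-7-yl)oxy]-6,8-dimethoxy-2H-chromen-2-one | COc1cc2cc(Oc3c(OC)cc4ccc(=O)oc4c3OC)c(=O)oc2c(OC)c1O | target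

**Step count and risks**

Total step count: 10. Longest linear sequence: 10 steps (1 to 10 in a row; aldehyde 7 is drawn on twice, in steps 5 and 9).

Steps most likely to fail:

1. Step 1 (key step, proposed new method). The sequence may stop at the O-acylated 2-pyrone, or 1 may be consumed by self-aldol condensation or double addition to 2, so that closure on carbon never becomes the main course. The fallback uses known chemistry only. It cannot set out from a compound of the route, since 1 and 2 are both given up; it starts from purchased 2,6-dimethoxyphenol F1 and rejoins the route at 7, replacing steps 1 to 4. Benzylation (BnBr, K2CO3, DMF) should give 2-(benzyloxy)-1,3-dimethoxybenzene F2. Vilsmeier–Haack formylation (POCl3, DMF, 80 °C) is expected at C4, as with 1,2,3-trimethoxybenzene, to give 3-(benzyloxy)-2,4-dimethoxybenzaldehyde F3. Baeyer–Villiger oxidation with mCPBA in CH2Cl2 should give 3-(benzyloxy)-2,4-dimethoxyphenyl formate F4, and methanolysis (K2CO3, MeOH) the free 3-(benzyloxy)-2,4-dimethoxyphenol F5. Magnesium-mediated ortho-formylation (MgCl2, Et3N, paraformaldehyde, MeCN, reflux) can only take the single open ortho position and should deliver 7.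

2. Step 9. Condensation through the acetyl group of the anhydride (leading to a 3-unsubstituted coumarin) or simple O-acetylation of the hindered phenol of 7 may outrun formation and cyclisation of the aryloxyacetyl ester. The fallback sets out from 15 and 7 and returns at 18, making the ester bond first without a competing acyl donor. Acid 15 is treated with (COCl)2 and catalytic DMF in CH2Cl2 to give 2-[(6,8-dimethoxy-2-oxo-2H-chromen-7-yl)oxy]acetyl chloride F6. This acylates the phenol of 7 (Et3N, DMAP, CH2Cl2, 0 °C) to give ester 17, now isolated. A separate intramolecular Knoevenagel-type aldol condensation (DBU, MeCN, 60 °C) should then close the lactone ring to 18.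

3. Step 3. The electron-rich ortho-hydroxybenzyl aluminate may lose oxide to an ortho-quinone methide, which hydride would reduce further to the cresol, and the salicyl alcohol may oligomerise on work-up. The fallback sets out from 5 and returns at 7, replacing steps 3 and 4 and masking the phenol during the redox adjustment. Benzylation of the chelated phenol (BnBr, K2CO3, DMF, 80 °C) should give ethyl 2,4-bis(benzyloxy)-3,5-dimethoxybenzoate F7. LiAlH4 in THF then gives [2,4-bis(benzyloxy)-3,5-dimethoxyphenyl]methanol F8, and MnO2 in CH2Cl2 gives 2,4-bis(benzyloxy)-3,5-dimethoxybenzaldehyde F9. Chelation-controlled cleavage of the benzyl ether ortho to the aldehyde with MgBr2·OEt2 (toluene–Et2O, reflux) should return 7.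

Further compounds
F1 | step 1 | 2,6-dimethoxyphenol (purchased) | COc1cccc(OC)c1O
F2 | step 1 | 2-(benzyloxy)-1,3-dimethoxybenzene | COc1cccc(OC)c1OCc1ccccc1
F3 | step 1 | 3-(benzyloxy)-2,4-dimethoxybenzaldehyde | COc1ccc(C=O)c(OC)c1OCc1ccccc1
F4 | step 1 | 3-(benzyloxy)-2,4-dimethoxyphenyl formate | COc1ccc(OC=O)c(OC)c1OCc1ccccc1
F5 | step 1 | 3-(benzyloxy)-2,4-dimethoxyphenol | COc1ccc(O)c(OC)c1OCc1ccccc1
F6 | step 9 | 2-[(6,8-dimethoxy-2-oxo-2H-chromen-7-yl)oxy]acetyl chloride | COc1cc2ccc(=O)oc2c(OC)c1OCC(Cl)=O
F7 | step 3 | ethyl 2,4-bis(benzyloxy)-3,5-dimethoxybenzoate | CCOC(=O)c1cc(OC)c(OCc2ccccc2)c(OC)c1OCc1ccccc1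
F8 | step 3 | [2,4-bis(benzyloxy)-3,5-dimethoxyphenyl]methanol | OCc1cc(OC)c(OCc2ccccc2)c(OC)c1OCc1ccccc1
F9 | step 3 | 2,4-bis(benzyloxy)-3,5-dimethoxybenzaldehyde | O=Cc1cc(OC)c(OCc2ccccc2)c(OC)c1OCc1ccccc1
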